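**Retrosynthetic overview**

1. The target is three identical (2R,3R)-2,3-cis 7,8,4'-trihydroxyflavan ("epioritin") units joined twice C4→C6, the lower unit being the all-cis flavan-3,4-diol. Cutting both C4–C6 bonds (C4 cation from a thioether donor, C6 of ring A as nucleophile) leads back to one perbenzylated all-cis chroman-4-ol.
2. The route rests on this feature: in ring C of every unit C2 and C3 are adjacent oxygen-bearing stereocentres, C2 carries ring B (4-hydroxyphenyl), and C4 is the carbon that joins C3 to ring A. This is the pattern of a glycolate syn-aldol adduct of 4-benzyloxybenzaldehyde whose acyl carbon becomes C4.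
3. Monomer: auxiliary-controlled glycolate aldol (C2–C3, both centres), Weinreb amide, aryl ketone (C4–C4a, ring A as a 2-bromoaryl Grignard reagent), hydroxyl-directed 1,3-anti reduction (C4), copper-catalysed O1–C8a etherification with retention at C2.
4. Ring order: rings A and B are bought; ring C is the only ring formed, closed last in the monomer. Then donor + acceptor give the dimer, a second donor gives the trimer, followed by deacetylation and hydrogenolysis.

Key step: step 2

Remark on the chemistry: an alkoxide β to an aryl ketone is open to retro-aldol cleavage, and a 2,3-cis 3-alkoxychroman-4-one to base epimerisation at C3. The ketone is therefore reduced before ring C is closed, and ring A carries bromine for an etherification that needs no carbonyl activation.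

Remark on names: "epioritin" means the (2R,3R)-2-(4-hydroxyphenyl)chroman-3,7,8-triol unit; 4β is trans and 4α is cis to the 3-oxygen. The thioether donor is written as the expected 3,4-trans epimer; either epimer would serve, since C4 is ionised when it is used.

**Route**

Step 1
Reactants: 1 (S)-4-benzyl-2-oxazolidinone; 2 benzyloxyacetyl chloride
Product: 3 (S)-4-benzyl-3-[(benzyloxy)acetyl]oxazolidin-2-one
Conditions: n-BuLi (1.0 equiv), THF, −78 °C; then 2, −78 → 0 °C
Reagents that add atoms: none
Why: N-acylation of the lithiated oxazolidinone by the acid chloride (standard imide formation) should be clean at low temperature and creates no stereocentre.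

Step 2
Reactants: 3 (S)-4-benzyl-3-[(benzyloxy)acetyl]oxazolidin-2-one; 4 4-benzyloxybenzaldehyde
Product: 7 (S)-4-benzyl-3-[(2S,3R)-2-(benzyloxy)-3-[4-(benzyloxy)phenyl]-3-hydroxypropanoyl]oxazolidin-2-one (syn aldol adduct), via Z dibutylboron enolate 5 (not isolated), via dibutylboron aldolate 6 (not isolated)
Conditions: Bu2BOTf (1.2 equiv), Et3N (1.4 equiv), CH2Cl2, −78 → 0 °C; then 4 (1.1 equiv), −78 → 0 °C; pH 7 buffer, MeOH, 30% H2O2, 0 °C
Reagents that add atoms: none
Why: Soft enolisation of imide 3 with Bu2BOTf and Et3N gives the Z boron enolate 5, which adds to aldehyde 4 through a closed Zimmerman–Traxler chair with the aryl group equatorial and forms the bond that becomes C2–C3 of ring C. The closest known reaction type is the Evans boron syn-aldol of N-glycolyl oxazolidinones with aromatic aldehydes. No ring is closed in this step. Both new stereocentres arise in the one transition state: the Z enolate geometry fixes the syn relation of the 2-benzyloxy and 3-hydroxyl groups, and the (S)-benzyl group of the auxiliary, held with its carbonyl dipole opposed to the enolate oxygen, shields one enolate face so that the (2S,3R) adduct should form, which maps onto (2R,3R) of the flavan. The step needs syn over anti and one enolate face over the other; complete Z enolisation by the dialkylboron triflate and the dipole-minimised auxiliary conformation secure this, and the α-benzyloxy group cannot chelate boron, whose two free sites are taken by the enolate and aldehyde oxygens.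

Step 3
Reactants: 7 syn aldol adduct
Product: 8 (2S,3R)-2-(benzyloxy)-3-[4-(benzyloxy)phenyl]-3-hydroxy-N-methoxy-N-methylpropanamide
Conditions: MeNH(OMe)·HCl (3 equiv), AlMe3 (3 equiv), CH2Cl2, −20 → 0 °C; aq. Rochelle salt
Reagents that add atoms: N,O-dimethylhydroxylamine hydrochloride, CNOC.Cl
Why: Weinreb transamidation by the aluminium amide is assisted by the free β-hydroxyl, releases the auxiliary, and touches neither the α-hydrogen nor the benzylic C–O bond, so both stereocentres are kept.

Step 4
Reactants: 9 3-bromocatechol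
Product: 10 1,2-bis(benzyloxy)-3-bromobenzene
Conditions: BnBr (2.3 equiv), K2CO3 (3 equiv), DMF, 50 °C
Reagents that add atoms: benzyl bromide, BrCc1ccccc1
Why: Williamson etherification of both phenols; no stereocentre is involved.

Step 5
Reactants: 10 1,2-bis(benzyloxy)-3-bromobenzene
Product: 11 1,2-bis(benzyloxy)-3-bromo-4-iodobenzene
Conditions: NIS (1.05 equiv), TFA (cat.), MeCN, 0 °C → rt
Reagents that add atoms: N-iodosuccinimide, O=C1CCC(=O)N1I
Why: Electrophilic aromatic iodination should occur para to the C1 benzyloxy group, the only alkoxy group able to lie in the ring plane (the C2 benzyloxy group is flanked on both sides), which places iodine next to bromine.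

Step 6
Reactants: 8 Weinreb amide; 11 1,2-bis(benzyloxy)-3-bromo-4-iodobenzene
Product: 14 (2S,3R)-2-(benzyloxy)-1-[3,4-bis(benzyloxy)-2-bromophenyl]-3-[4-(benzyloxy)phenyl]-3-hydroxypropan-1-one, via arylmagnesium chloride 12 (not isolated), via chloromagnesium alkoxide 13 (not isolated)
Conditions: 11 (1.5 equiv), i-PrMgCl·LiCl (1.5 equiv), THF, −40 °C; separately 8, i-PrMgCl (1.0 equiv), THF, −40 °C; combine, −40 → 0 °C; aq. NH4Cl
Reagents that add atoms: none
Why: Iodine–magnesium exchange is far faster than bromine–magnesium exchange and the 2-bromoarylmagnesium chloride is stable below 0 °C, and its addition to the amide stops at the N-methoxy chelate (Weinreb ketone synthesis), so the ketone appears only on work-up and the α-centre is not exposed to base.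

Step 7
Reactants: 14 aryl ketone
Product: 15 (1R,2S,3R)-2-(benzyloxy)-1-[3,4-bis(benzyloxy)-2-bromophenyl]-3-[4-(benzyloxy)phenyl]propane-1,3-diol
Conditions: Me4NBH(OAc)3 (6 equiv), MeCN/AcOH (1:1), −20 → 0 °C
Reagents that add atoms: none
Why: Evans–Saksena reduction: the C3 hydroxyl exchanges an acetate on boron and delivers hydride intramolecularly through a chair six-membered transition state, which should give the 1,3-anti diol with the new C1 centre R (also 1,2-anti to the benzyloxy group, so α-alkoxy chelation would favour the same isomer).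

Step 8
Reactants: 15 1,3-anti diol
Product: 16 (2R,3R,4R)-3,7,8-tris(benzyloxy)-2-[4-(benzyloxy)phenyl]chroman-4-ol (all-cis)
Conditions: CuI (10 mol %), 3,4,7,8-tetramethyl-1,10-phenanthroline (20 mol %), Cs2CO3 (2 equiv), toluene, 110 °C, argon
Reagents that add atoms: none
Why: Copper-catalysed intramolecular Ullmann etherification closes O1–C8a: only the C3 hydroxyl can reach the C–Br carbon through a six-membered ring (the C1 hydroxyl would have to form a four-membered ring), no bond to a stereocentre is broken, and without a carbonyl group neither retro-aldol cleavage nor epimerisation can occur.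

Step 9
Reactants: 16 all-cis chroman-4-ol
Product: 17 (2R,3S,4S)-4-(benzylsulfanyl)-3,7,8-tris(benzyloxy)-2-[4-(benzyloxy)phenyl]chromane (thioether donor)
Conditions: BnSH (5 equiv), BF3·OEt2 (0.3 equiv), CH2Cl2, −40 → 0 °C
Reagents that add atoms: benzyl mercaptan, SCc1ccccc1
Why: Acid-promoted SN1 thiolysis at C4: the hydroxyl ionises to the cation stabilised by the para 7-benzyloxy group and the ortho ring oxygen, the excess thiol outruns self-condensation, and the thiol should add trans to the axial 3-benzyloxy group (a centre that is ionised again later).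

Step 10
Reactants: 16 all-cis chroman-4-ol
Product: 18 (2R,3S,4R)-3,7,8-tris(benzyloxy)-2-[4-(benzyloxy)phenyl]chroman-4-yl acetate (acceptor; same all-cis geometry as 16)
Conditions: Ac2O (3 equiv), pyridine, DMAP (cat.), CH2Cl2, 0 °C → rt
Reagents that add atoms: acetic anhydride, CC(=O)OC(C)=O
Why: DMAP-catalysed O-acetylation proceeds with retention at C4, removes the O-nucleophilicity of the C4 oxygen, and gives a group that thiophilic silver does not activate.

Step 11
Reactants: 17 thioether donor; 18 acetate acceptor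
Product: 19 octa-O-benzyl epioritin-(4β→6)-epioritin-4α-ol 4-O-acetate (dimer)
Conditions: 18 (3 equiv), AgBF4 (2 equiv), 2,6-di-tert-butyl-4-methylpyridine (1.5 equiv), 4 Å molecular sieves, THF, 0 °C, dark; 17 (1 equiv) added over 1 h; excess 18 recovered
Reagents that add atoms: none
Why: Thiophile-promoted Friedel–Crafts coupling: AgBF4 removes the benzylthio group of 17 and the C4 cation is attacked by C6 of 18 (para to the ring oxygen and ortho to the 7-benzyloxy group, whereas C5 lacks such activation) from the face opposite the axial 3-benzyloxy group, which should set the new C4 centre 3,4-trans as in the target, while the acetate of 18 is inert to silver, the hindered pyridine takes up the acid, and the excess of 18 holds back self-condensation of 17.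

Step 12
Reactants: 17 thioether donor; 19 dimer
Product: 20 dodeca-O-benzyl epioritin-(4β→6)-epioritin-(4β→6)-epioritin-4α-ol 4-O-acetate (trimer)
Conditions: 19 (2.5 equiv), AgBF4 (2 equiv), 2,6-di-tert-butyl-4-methylpyridine (1.5 equiv), 4 Å molecular sieves, THF, 0 °C, dark; 17 (1 equiv) added over 2 h; excess 19 recovered
Reagents that add atoms: none
Why: The same silver-promoted Friedel–Crafts coupling: the only strongly activated free position of 19 is C6 of its upper unit (C6 of the lower unit is already substituted), and attack on the cation anti to the 3-benzyloxy group should again give the 3,4-trans C4 centre of the new upper unit.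

Step 13
Reactants: 20 trimer acetate
Product: 21 dodeca-O-benzyl epioritin-(4β→6)-epioritin-(4β→6)-epioritin-4α-ol
Conditions: K2CO3 (0.5 equiv), MeOH/THF (1:1), rt
Reagents that add atoms: none
Why: Base-catalysed transesterification (Zemplén-type methanolysis) cleaves the acetate at the acyl carbon, so the C4–O bond and its configuration are untouched, and benzyl ethers and interflavan bonds are stable to carbonate.

Step 14
Reactants: 21 dodeca-O-benzyl trimer
Product: 22 epioritin-(4β→6)-epioritin-(4β→6)-epioritin-4α-ol (CNP0140823.1)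
Conditions: H2 (1 atm), Pd(OH)2/C, THF/MeOH (1:1), rt; filtered under argon; Sephadex LH-20
Reagents that add atoms: none
Why: Catalytic hydrogenolysis cleaves the twelve O–CH2Ph bonds (nine aryl and three alkyl benzyl ethers) under neutral conditions without touching a stereocentre, and the neutral medium, room temperature and prompt filtration are meant to spare the benzylic C4 hydroxyl and the ring C–O bonds.

**Compound list**

1 | (S)-4-benzyl-2-oxazolidinone | O=C1N[C@@H](Cc2ccccc2)CO1 | starting material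
2 | benzyloxyacetyl chloride | O=C(Cl)COCc1ccccc1 | starting material
3 | (S)-4-benzyl-3-[(benzyloxy)acetyl]oxazolidin-2-one | O=C(COCc1ccccc1)N1[C@@H](Cc2ccccc2)COC1=O | intermediate
4 | 4-benzyloxybenzaldehyde | O=Cc1ccc(OCc2ccccc2)cc1 | starting material
5 | Z dibutylboron enolate of 3 (not isolated) | CCCCB(CCCC)O/C(=C\OCc1ccccc1)N1[C@@H](Cc2ccccc2)COC1=O | intermediate
6 | dibutylboron aldolate of 7 (not isolated) | CCCCB(CCCC)O[C@H](c1ccc(OCc2ccccc2)cc1)[C@H](OCc1ccccc1)C(=O)N1[C@@H](Cc2ccccc2)COC1=O | intermediate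
7 | (S)-4-benzyl-3-[(2S,3R)-2-(benzyloxy)-3-[4-(benzyloxy)phenyl]-3-hydroxypropanoyl]oxazolidin-2-one | O[C@H](c1ccc(OCc2ccccc2)cc1)[C@H](OCc1ccccc1)C(=O)N1[C@@H](Cc2ccccc2)COC1=O | intermediate
8 | (2S,3R)-2-(benzyloxy)-3-[4-(benzyloxy)phenyl]-3-hydroxy-N-methoxy-N-methylpropanamide | O[C@H](c1ccc(OCc2ccccc2)cc1)[C@H](OCc1ccccc1)C(=O)N(C)OC | intermediate
9 | 3-bromocatechol | Oc1cccc(Br)c1O | starting material
10 | 1,2-bis(benzyloxy)-3-bromobenzene | Brc1cccc(OCc2ccccc2)c1OCc1ccccc1 | intermediate
11 | 1,2-bis(benzyloxy)-3-bromo-4-iodobenzene | Ic1ccc(OCc2ccccc2)c(OCc2ccccc2)c1Br | intermediate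
12 | [3,4-bis(benzyloxy)-2-bromophenyl]magnesium chloride (not isolated) | Cl[Mg]c1ccc(OCc2ccccc2)c(OCc2ccccc2)c1Br | intermediate
13 | chloromagnesium alkoxide of 8 (not isolated) | Cl[Mg]O[C@H](c1ccc(OCc2ccccc2)cc1)[C@H](OCc1ccccc1)C(=O)N(C)OC | intermediate
14 | (2S,3R)-2-(benzyloxy)-1-[3,4-bis(benzyloxy)-2-bromophenyl]-3-[4-(benzyloxy)phenyl]-3-hydroxypropan-1-one | O[C@H](c1ccc(OCc2ccccc2)cc1)[C@H](OCc1ccccc1)C(=O)c1ccc(OCc2ccccc2)c(OCc2ccccc2)c1Br | intermediate
15 | (1R,2S,3R)-2-(benzyloxy)-1-[3,4-bis(benzyloxy)-2-bromophenyl]-3-[4-(benzyloxy)phenyl]propane-1,3-diol | O[C@H](c1ccc(OCc2ccccc2)cc1)[C@H](OCc1ccccc1)[C@H](O)c1ccc(OCc2ccccc2)c(OCc2ccccc2)c1Br | intermediate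
16 | (2R,3R,4R)-3,7,8-tris(benzyloxy)-2-[4-(benzyloxy)phenyl]chroman-4-ol (all-cis) | c1cc2c(c(OCc3ccccc3)c1OCc1ccccc1)O[C@H](c1ccc(OCc3ccccc3)cc1)[C@H](OCc1ccccc1)[C@@H]2O | intermediate
17 | (2R,3S,4S)-4-(benzylsulfanyl)-3,7,8-tris(benzyloxy)-2-[4-(benzyloxy)phenyl]chromane (2,3-cis-3,4-trans) | c1cc2c(c(OCc3ccccc3)c1OCc1ccccc1)O[C@H](c1ccc(OCc3ccccc3)cc1)[C@H](OCc1ccccc1)[C@H]2SCc1ccccc1 | intermediate
18 | (2R,3S,4R)-3,7,8-tris(benzyloxy)-2-[4-(benzyloxy)phenyl]chroman-4-yl acetate (all-cis) | c1cc2c(c(OCc3ccccc3)c1OCc1ccccc1)O[C@H](c1ccc(OCc3ccccc3)cc1)[C@H](OCc1ccccc1)[C@@H]2OC(C)=O | intermediate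
19 | octa-O-benzyl epioritin-(4β→6)-epioritin-4α-ol 4-O-acetate | c5ccccc5COc1ccc([C@H]2Oc3c(ccc(OCc5ccccc5)c3OCc5ccccc5)[C@H](c3cc4c(c(OCc5ccccc5)c3OCc5ccccc5)O[C@H](c3ccc(OCc5ccccc5)cc3)[C@H](OCc5ccccc5)[C@@H]4OC(C)=O)[C@H]2OCc5ccccc5)cc1 | intermediate
20 | dodeca-O-benzyl epioritin-(4β→6)-epioritin-(4β→6)-epioritin-4α-ol 4-O-acetate | c5ccccc5COc1ccc([C@H]2Oc3c(ccc(OCc5ccccc5)c3OCc5ccccc5)[C@H](c3cc4c(c(OCc5ccccc5)c3OCc5ccccc5)O[C@H](c3ccc(OCc5ccccc5)cc3)[C@H](OCc5ccccc5)[C@H]4c3cc4c(c(OCc5ccccc5)c3OCc5ccccc5)O[C@H](c3ccc(OCc5ccccc5)cc3)[C@H](OCc5ccccc5)[C@@H]4OC(C)=O)[C@H]2OCc5ccccc5)cc1 | intermediate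
21 | dodeca-O-benzyl epioritin-(4β→6)-epioritin-(4β→6)-epioritin-4α-ol | c5ccccc5COc1ccc([C@H]2Oc3c(ccc(OCc5ccccc5)c3OCc5ccccc5)[C@H](c3cc4c(c(OCc5ccccc5)c3OCc5ccccc5)O[C@H](c3ccc(OCc5ccccc5)cc3)[C@H](OCc5ccccc5)[C@H]4c3cc4c(c(OCc5ccccc5)c3OCc5ccccc5)O[C@H](c3ccc(OCc5ccccc5)cc3)[C@H](OCc5ccccc5)[C@@H]4O)[C@H]2OCc5ccccc5)cc1 | intermediate
22 | epioritin-(4β→6)-epioritin-(4β→6)-epioritin-4α-ol; upper and middle units (2R,3R,4S), lower unit (2R,3R,4R) | Oc1ccc([C@H]2Oc3c(ccc(O)c3O)[C@H](c3cc4c(c(O)c3O)O[C@H](c3ccc(O)cc3)[C@H](O)[C@H]4c3cc4c(c(O)c3O)O[C@H](c3ccc(O)cc3)[C@H](O)[C@@H]4O)[C@H]2O)cc1 | target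

**Step count**

Total: 14 steps. Longest linear sequence: 11 steps (1, 2, 3, 6, 7, 8, 10, 11, 12, 13, 14).

**Steps most likely to fail**

1. Step 12 (second coupling). The risk is loss of chemoselectivity in the capture of the cation: the donor's own C6 and the free C6 of the newly formed trimer compete with the dimer, so that donor self-condensation and further chain growth accompany the single addition. The same process threatens step 11, where the cheap monomer can be used in larger excess. The fallback caps C6 of the donor with bromine. It sets out from 16: NBS in CH2Cl2 at −20 °C should brominate the most electron-rich ring position to give (2R,3R,4R)-6-bromo-3,7,8-tris(benzyloxy)-2-[4-(benzyloxy)phenyl]chroman-4-ol F1. Benzyl mercaptan with catalytic BF3·OEt2 converts this into the 6-bromo thioether donor F2. F2 and 19 in a near 1:1 ratio, with AgBF4 and the hindered pyridine as in step 12, should give the 6-bromo trimer acetate F3, which can neither self-condense nor take up another unit. K2CO3 in MeOH/THF gives the 6-bromo trimer 4-ol F4. Hydrogenolysis over Pd(OH)2/C with NaHCO3 present removes the bromine together with the twelve benzyl groups, and the sequence comes back to the route at 22.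

2. Step 8 (ring closure). The risk is slow insertion of copper into the doubly ortho-substituted, electron-rich C–Br bond, so that hydrodebromination or intermolecular etherification takes over. The fallback closes the same O1–C8a bond without a metal, by displacement of fluoride. It sets out from 8 and commercial 3-fluorocatechol:
   - Dibenzylation (BnBr, K2CO3, DMF) gives 1,2-bis(benzyloxy)-3-fluorobenzene F5.
   - NBS in MeCN brominates para to the unflanked benzyloxy group to give 1-bromo-3,4-bis(benzyloxy)-2-fluorobenzene F6.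
   - Bromine–lithium exchange (n-BuLi, THF, −78 °C) gives [3,4-bis(benzyloxy)-2-fluorophenyl]lithium F7, which is added at −78 °C to the alkoxide 13 to give the fluoro ketone F8.
   - Me4NBH(OAc)3 as in step 7 gives the 1,3-anti fluoro diol F9.
   - KOtBu in DMSO at 60 °C should then bring about intramolecular nucleophilic aromatic substitution of fluoride by the C3 alkoxide, with retention at that carbon and again with no carbonyl group present, and the sequence comes back to the route at 16.

3. Step 14 (hydrogenolysis). The risk is over-reduction: once the 7-hydroxyl para to C4 of the lower unit is unmasked, hydrogenolysis of the benzylic C4–OH bond can follow the O-debenzylation. The fallback carries C4 of the lower unit through the hydrogenolysis as a ketone and sets the carbinol last. It sets out from 21: Dess–Martin periodinane in CH2Cl2 with NaHCO3 oxidises the one free hydroxyl to give the dodeca-O-benzyl trimer with a lower-unit chroman-4-one F10. Hydrogenolysis over Pd(OH)2/C (an aryl ketone conjugated to two ring-A oxygens is not reduced under these conditions) gives the free-phenolic trimer ketone F11. NaBH4 in EtOH at 0 °C should deliver hydride to C4 from the face opposite the axial 3-hydroxyl, giving the all-cis diol, and the sequence comes back to the route at 22.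

**Further compounds**

F1 | step 12 | (2R,3R,4R)-6-bromo-3,7,8-tris(benzyloxy)-2-[4-(benzyloxy)phenyl]chroman-4-ol | Brc1cc2c(c(OCc3ccccc3)c1OCc1ccccc1)O[C@H](c1ccc(OCc3ccccc3)cc1)[C@H](OCc1ccccc1)[C@@H]2O
F2 | step 12 | (2R,3S,4S)-4-(benzylsulfanyl)-6-bromo-3,7,8-tris(benzyloxy)-2-[4-(benzyloxy)phenyl]chromane | Brc1cc2c(c(OCc3ccccc3)c1OCc1ccccc1)O[C@H](c1ccc(OCc3ccccc3)cc1)[C@H](OCc1ccccc1)[C@H]2SCc1ccccc1
F3 | step 12 | 6-bromo (upper unit) dodeca-O-benzyl epioritin-(4β→6)-epioritin-(4β→6)-epioritin-4α-ol 4-O-acetate | c5ccccc5COc1ccc([C@H]2Oc3c(cc(Br)c(OCc5ccccc5)c3OCc5ccccc5)[C@H](c3cc4c(c(OCc5ccccc5)c3OCc5ccccc5)O[C@H](c3ccc(OCc5ccccc5)cc3)[C@H](OCc5ccccc5)[C@H]4c3cc4c(c(OCc5ccccc5)c3OCc5ccccc5)O[C@H](c3ccc(OCc5ccccc5)cc3)[C@H](OCc5ccccc5)[C@@H]4OC(C)=O)[C@H]2OCc5ccccc5)cc1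
F4 | step 12 | 6-bromo (upper unit) dodeca-O-benzyl epioritin-(4β→6)-epioritin-(4β→6)-epioritin-4α-ol | c5ccccc5COc1ccc([C@H]2Oc3c(cc(Br)c(OCc5ccccc5)c3OCc5ccccc5)[C@H](c3cc4c(c(OCc5ccccc5)c3OCc5ccccc5)O[C@H](c3ccc(OCc5ccccc5)cc3)[C@H](OCc5ccccc5)[C@H]4c3cc4c(c(OCc5ccccc5)c3OCc5ccccc5)O[C@H](c3ccc(OCc5ccccc5)cc3)[C@H](OCc5ccccc5)[C@@H]4O)[C@H]2OCc5ccccc5)cc1
F5 | step 8 | 1,2-bis(benzyloxy)-3-fluorobenzene | Fc1cccc(OCc2ccccc2)c1OCc1ccccc1
F6 | step 8 | 1-bromo-3,4-bis(benzyloxy)-2-fluorobenzene | Brc1ccc(OCc2ccccc2)c(OCc2ccccc2)c1F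
F7 | step 8 | [3,4-bis(benzyloxy)-2-fluorophenyl]lithium | [Li]c1ccc(OCc2ccccc2)c(OCc2ccccc2)c1F
F8 | step 8 | (2S,3R)-2-(benzyloxy)-1-[3,4-bis(benzyloxy)-2-fluorophenyl]-3-[4-(benzyloxy)phenyl]-3-hydroxypropan-1-one | O[C@H](c1ccc(OCc2ccccc2)cc1)[C@H](OCc1ccccc1)C(=O)c1ccc(OCc2ccccc2)c(OCc2ccccc2)c1F
F9 | step 8 | (1R,2S,3R)-2-(benzyloxy)-1-[3,4-bis(benzyloxy)-2-fluorophenyl]-3-[4-(benzyloxy)phenyl]propane-1,3-diol | O[C@H](c1ccc(OCc2ccccc2)cc1)[C@H](OCc1ccccc1)[C@H](O)c1ccc(OCc2ccccc2)c(OCc2ccccc2)c1F
F10 | step 14 | dodeca-O-benzyl trimer with the lower unit as its 2,3-cis chroman-4-one | c5ccccc5COc1ccc([C@H]2Oc3c(ccc(OCc5ccccc5)c3OCc5ccccc5)[C@H](c3cc4c(c(OCc5ccccc5)c3OCc5ccccc5)O[C@H](c3ccc(OCc5ccccc5)cc3)[C@H](OCc5ccccc5)[C@H]4c3cc4c(c(OCc5ccccc5)c3OCc5ccccc5)O[C@H](c3ccc(OCc5ccccc5)cc3)[C@H](OCc5ccccc5)C4=O)[C@H]2OCc5ccccc5)cc1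
F11 | step 14 | free-phenolic trimer with the lower unit as its 2,3-cis chroman-4-one | Oc1ccc([C@H]2Oc3c(ccc(O)c3O)[C@H](c3cc4c(c(O)c3O)O[C@H](c3ccc(O)cc3)[C@H](O)[C@H]4c3cc4c(c(O)c3O)O[C@H](c3ccc(O)cc3)[C@H](O)C4=O)[C@H]2O)cc1
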